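The constants used here were drawn at random within sensible limits; the rest is arithmetic.

I had to choose the charge for the next run, and I began with the easy step of writing down what was charged and what was asked.

    initiator → 2 initiating radical (k1 = 0.0016 /s)
    starting material + initiating radical → capped initiator + first chain carrier (k2 = 1.6 × 10⁷ /M/s)
    reagent + first chain carrier ⇌ target + second chain carrier (K3 = 2.1, k3 = 5.6 × 10⁵ /M/s)
    starting material + second chain carrier → released group + first chain carrier (k4 = 2.7 × 10⁷ /M/s)
    2 second chain carrier → ended chains (k5 = 1 × 10⁹ /M/s)
    target → over-reaction product (k6 = 0.0032 /s)

| flask | starting material | reagent | initiator | time | remark |
|---|---|---|---|---|---|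
| midnight | 0.050 M | 0.0650 M (fed, over 8.00 min) | 0.25 mM | 8.0 min | a stirred flask in which reagent is dosed at a steady rate over 8.00 min without added volume, worked up at 8.0 min |
| dusk | 0.050 M | 0.0650 M | 0.25 mM | 8.0 min | everything together in a closed stirred flask, run for 8.0 min |
| autumn | 0.050 M | 0.0650 M | 0.25 mM |  | one stirred flow tank at steady state, fed with the mixture as stated, mean residence time 8.0 min |
| noon | 0.050 M (fed, over 8.00 min) | 0.0650 M | 0.25 mM | 8.0 min | all but starting material at the start; starting material goes in evenly over 8.00 min, the run ends at 8.0 min |

- where a step has two of a species, its rate is k times that concentration squared, and two are used at each turn
- the stated concentrations are those of everything mixed, before any reaction; amounts are the same in each set-up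
- the feed brings no volume worth counting
- run time (midnight): 8.0 min

* the set-up with the highest amount of target at the outlet or at the end, in percent of the starting material put in ("none" if the first two lie within 2 percentage points) (midnight / dusk / autumn / noon / none)
* amount of target at the outlet or at the end, in percent of the starting material put in, midnight
* amount of target at the outlet or at the end, in percent of the starting material put in, dusk
* amount of target at the outlet or at the end, in percent of the starting material put in, autumn
* amount of target at the outlet or at the end, in percent of the starting material put in, noon

1. The two chain steps together turn one starting material and one reagent into one target and one released group. With 0.050 M of starting material against 0.0650 M of reagent, starting material was the limiting reagent, so I reckoned each yield on it.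

2. I worked in powers of ten. I called the decade time of target the time in which the over-reaction step lowers target by a factor of 10, which is 2.3/k6 = 12.0 min.

3. For dusk at the start, setting radical supply equal to chain ending gave c(second chain carrier) = sqrt(k1·c(initiator)/k5) = 2.00 × 10⁻⁸ M. Starting material in dusk then has a pseudo-first-order lifetime of 1.85 s. This is far shorter than the decade time, so I took target in dusk to be born at once. For the other flasks I assumed the same, that target is born as soon as the partners meet, with its age the time since then.

4. In dusk, target is born at the start and ages 0.668 decades, which leaves 21.5 %. In noon, target is born evenly over 8.00 min, and averaging the survivors gives 51.1 %. In midnight, the feed has delivered as much reagent as the charge of starting material at 6.15 min, and the target then ages for the remaining time, which gives 41.2 %. In autumn, the tank's spread of ages gives 39.4 %.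

5. My noon figure stood above the others by 9.9 percentage points over the next best, beyond the margin of 2 points. I therefore chose to charge reagent and initiator at the start and to dose starting material.

6. The forecast gave 41 % for midnight, 21.7 % for dusk, 39.1 % for autumn and 50.4 % for noon, and named noon, saying: “Dosing starting material makes target late and evenly right up to the end”.

7. The flasks gave 41.2 % for midnight, 21.7 % for dusk, 39.2 % for autumn and 50.9 % for noon. Noon was the highest, so the next run stayed as chosen.

8. In dusk, half of the turnover of starting material with second chain carrier was done by 1.87 s, far inside the decade time of 12.0 min, and at 8.0 min over-reaction product held 78.3 % of the starting material charged. The dusk flask left until 30 min had aged 2.50 decades, which reckons to 0.315 %, and it held 0.317 % of target.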